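(The earlier runs and the new flask were generated by integration on assumed constants; the scatter is artificial.)

A small charge of impurity, 3.4 mM, would take 24.3 % of the initiator in the blue run but 48.6 % in the flask if the two react one for one. The decision is whether the flask can be charged this low and left for 4.0 d.

| flask | free monomer | initiator | impurity | remark | time |
|---|---|---|---|---|---|
| blue | 0.20 M | 14 mM | 3.4 mM | run made earlier |  |
| flask | 0.20 M | 7.0 mM | 3.4 mM |  | 4.0 d |

- blue (time / h: monomer in chains / %, free monomer / %): 1.50: 3.4, 95.7; 2.50: 7.2, 92.9; 4.00: 11.6, 87.0; 5.00: 16.2, 83.0; 8.00: 25.8, 73.6; 12.0: 37.8, 61.1; 20.0: 58.3, 41.7

(readings scatter by 0.5 percentage points)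

1. average number of monomer units in a chain (chains begun, living or dead) at 4.0 d
2. part of the free monomer that has reacted at 4.0 d

- the average divides the monomer in chains by the number of chains begun, living and dead together
- reactions considered so far: free monomer + initiator -> living end + monomer in chains; free monomer + living end -> monomer in chains + living end; initiator + impurity -> spent initiator
- the earlier runs do not show the number of chains; that part of a forecast is a guess
- no earlier run changes the charge of initiator; that part of a forecast is a guess

The quantity to carry is the surplus, the charge of initiator minus the charge of impurity: 3.60 mM in the flask and 10.6 mM in the blue run. If each unit of surplus becomes one living end, c(living end) stays constant, and free monomer falls pseudo-first-order, so ln of c(free monomer) at the charge over c(free monomer) grows in proportion to surplus times time. The blue run's last reading, 41.7 % at 20.0 h, gives a slope of 0.0437 h⁻¹. The flask has about a third of that surplus, so its slope is reckoned at 0.0149 h⁻¹, not the half that the initiator charge suggests. This reckoning gives c = 76.0 % and dp = 42.2, and on these estimates the flask is charged as written. It rests on a guess, since no earlier run changes the initiator charge.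

The forecast is slightly higher than this reckoning, with dp = 43 and c = 77 %, and it lists “complete impurity scavenging” among its guesses.

The flask gives dp = 43.3 and c = 77.9 %.

    free monomer + initiator → living end + monomer in chains (k = 0.0320 M⁻¹ min⁻¹)
    free monomer + living end → monomer in chains + living end, rate k2*[living end]*[free monomer] (k = 0.0740 M⁻¹ min⁻¹)
    initiator + impurity → spent initiator (k = 100 M⁻¹ min⁻¹)

At 4.00 d the flask holds 0.00360 M of living end beside 0.00340 M of spent initiator, with initiator at 0 %. A neighbouring flask charged with 0.028 M of initiator has a surplus of 24.6 mM, and 0.20 M of free monomer shared over that surplus is 8.13 units per chain. That flask reaches c = >99.9 % at 4.00 d, with dp = 8.27.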